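## The problem

Compound 26 (CNP0073203.1) is a C20 cage. A 2-oxabicyclo[2.2.2]octane (C10–C11–C12–C13–C14–C15, bridged by the ether oxygen and C16) is fused to a γ-lactone (C1, C2, C16, C15, O), to a cyclopentane (C8–C9–C10–C15–C16) and to an eight-membered carbocycle (C2 to C8 plus C16) that carries the enolised β-keto lactone. There are nine stereocentres. C12, C13, C15 and C16 are contiguous and fully substituted, while C4 and C6 lie in the flexible chain, remote from the cage. Once C12, C13 and C15 are fixed, the rigid bicycle can dictate C10, C16, C8 and C11, but nothing in the cage can set C4 and C6, so these must arrive in a pre-formed fragment. The fragile elements are the acidic C2=C3 enol, the ether oxygen on C16 (β to the C1, C3 and C7 carbonyls, so the bridge can open by retro-oxa-Michael reaction under base), the epimerisable C6 and C8 next to the C7 ketone, and the β-hydroxy ketone relation between C13–OH and any C11 carbonyl (retro-aldol). Closing the eight-membered ring is a separate difficulty. The enabling feature is the cyclopentane: C10 is α to the oxygen-bearing C11, C16 is the β-carbon of the lactone, and C9–C8 joins them as the β/α carbons of the C7 ketone. With C11 as a ketone and C1/C2/C16 as a tetronate, the ring is therefore the formal [3+2] adduct of a bridged keto tetronate and a vinyl ketone.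

## Retrosynthesis

**26 back to 24 (adjustments only).** The C13 alcohol is carried as a triethylsilyl ether (25) and the C11 alcohol as a ketone (24). The silyl ether prevents retro-aldol cleavage of C12–C13 whenever C11 is a carbonyl, and it screens one face of C11, so a small hydride should come from the ether-oxygen side and give C11–OH syn to C13–O. The reduction has to leave the C7 ketone alone, which is reasonable because C7 is α-branched on both sides.

**24 to 23 (cut C2–C3).** The eight-membered ring is opened at the bond between the lactone α-carbon and the enol carbon, which is a Claisen bond; this leaves lactone 23 with a methyl ester at C3. The neighbouring cuts are less attractive: C3–C4 or C6–C7 would need an enolate at a stereogenic methyl-bearing carbon, and C7–C8 is made in the annulation. In 23 the two reacting carbons hang cis from adjacent cage atoms (C16 and C8). The forward step needs lactone enolisation at C2 without loss of C6 and C8, and a medium-ring closure driven by deprotonation of the product.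

**23 to 16 + 21 (cut C9–C10 and C8–C16).** Both cyclopentane bonds are Michael bonds, so 23 divides into the bridged keto tetronate 16 (11 skeletal carbons, three stereocentres) and the vinyl ketone 21 (the C3–C9 chain with C4 and C6). This single step joins the halves and creates C10, C8 and C16. Other ways of making the cyclopentane would assemble the chain on the cage stepwise. The forward step requires the C10 enolate to add on the face turned toward the O–C16 bridge and the resulting C8 enolate to reach C16 before it is protonated.

**21 to 17.** The syn-1,3-dimethyl array comes from meso-2,4-dimethylglutaric anhydride 17. Desymmetrising methanolysis gives half ester 18, which is converted to Weinreb amide 19 and then to the vinyl ketone with vinylmagnesium bromide 20. The ester end becomes C3 and the acid end C7, so the opening must give the (2R,4S) half ester.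

**16 to 12 (cut O–C12 and C2–C16).** After two adjustments (C13 silylation, C11 oxidation: 16 ← 15 ← 14), the ether bridge is cut at C12. Diol 14 then comes from spirotetronic acid epoxide 13 by opening of a 12,13-epoxide at C12. The tetronate oxygen lies in the plane through C15 and C12, so it can reach only C12, and the opening with inversion fixes C12–O anti and C13–OH syn to the C15 oxygen in one event. The tetronate is cut at C2–C16 (Lacey–Dieckmann), giving acetate 12. In 12 the C11 oxygen and the C16 carboxyl are tied as a γ-lactone, so the Claisen step releases the C11 alcohol and no protecting group is needed there. A Diels–Alder route to a 3,4-dimethylcyclohexene was weighed, but it cannot place oxygen at C11 with the right regiochemistry.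

**12 to 9 (cut C12=C13).** Acetate 12 is the acetylation product of epoxy alcohol 11, which comes from alkene 10 by epoxidation anti to the lactone bridge. The tetrasubstituted alkene of 10 is cut by ring-closing metathesis to lactone 9, a cis-3,5-disubstituted butyrolactone with methallyl and isopropenyl arms. This removes the carbocycle and leaves two stereocentres.

**9 to 1.** Lactone 9 arises from ketone 7 by reagent-controlled reduction at C11 and translactonisation (via 8). Ketone 7 is the acylation product of acid 4 (via acid chloride 6) with stannane 5. The quaternary C15 of 4 comes from (S)-malic acid 1 through dioxolanone 2 and alkylation with methallyl bromide 3 (self-regeneration of stereocentres). C15 is therefore taken from the chiral pool, and C11, C12 and C13 are derived from it.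

## Roads not taken

**Alternative 1:** cut C10–C15 and C11–C12, and form the carbocycle of a bridged lactone by amine-catalysed Diels–Alder addition of 3-hydroxy-6-methyl-2-pyrone A2 to methyl (E)-3-borylacrylate A3, giving A1.
- Merits: the oxabicyclo[2.2.2] core, the C15 hydroxyl, the C12 methyl, a C11 oxygen equivalent (boronate) and a C10 carbon handle appear in one catalytic, potentially enantioselective step. For reaching the bicycle this road is clearly shorter than the chosen one, which spends ten steps on 16.
- Weak points: A1 is far from the target where it matters. The C13=C14 alkene must become a methyl-bearing tertiary carbinol with regio- and facial control. The lactone carbonyl must be turned into the tetronate carbon C16. C10 carries an ester that must be extended by C9 and C8. The cyclopentane and the eight-membered ring are still unaddressed.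
- Comparison: the chosen plan sets C12 and C13 in one stereospecific epoxide opening and obtains the C11 ketone needed for the annulation directly; the annulation then makes the cyclopentane with three stereocentres in one operation.

**Alternative 2:** cut C15–C16 and the lactone C–O bond. A samarium(II)-generated ketyl at C15 of keto ynoate A5 adds 5-exo-dig to the ynoate and lactonises to butenolide A4.
- Merits: ketyl–ynoate closures are dependable, the ring fusion is cis by necessity, and cyclopentane and lactone form together.
- Weak points: A5 already needs four contiguous stereocentres (C10–C13) on a cyclohexanone made from a dearomatised phenol, where absolute control is hard to introduce. After A4 the ether bridge must still be closed by adding a tertiary alcohol to a β,β-disubstituted butenolide, which is of uncertain thermodynamics before C2 is acylated. C8 is an unactivated methylene that must receive the whole C3–C7 chain.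
- Comparison: this road is linear and defers chain attachment and the medium ring. The chosen plan is convergent and brings C3–C9 with C4 and C6 in one fragment. In its favour, alternative 2 never exposes C6 to base, which the chosen plan does in two steps.

**Alternative 3:** cut C5–C6 and C6–C7. Diazoethane A8 adds to the C7 ketone of the seven-membered ketone A7 and migration of C5 gives the methyl enol ether A6.
- Merits: a seven-membered Dieckmann ring is much easier to close than the eight-membered ring, which is the weakest step after the annulation in the chosen plan. On ring closure this road is better.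
- Weak points: the ring expansion has to choose between migration of the C5 methylene and the C8 methine (the more substituted carbon usually migrates as well or better). It creates C6 without a controlling element, next to an epimerisable ketone, and competes with epoxide formation and double homologation. The Lewis acids normally needed are a threat to the tertiary alcohols and the ether bridge at the last stage. A6 still needs O-demethylation.
- Comparison: the chosen plan accepts a harder ring closure in exchange for C4 and C6 coming with certainty from a meso anhydride.

Key step: step 14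

Assumptions (remarks on the chemistry):
- Quinidine is taken to open anhydride 17 to the (2R,4S) half ester 18. Quinine and quinidine give opposite half esters in this reaction class, so quinine would be used if the sense is found reversed.
- Atom numbers C1–C16 are those of the target and are used for all intermediates.

## Steps

Step 1
Reactants: 1 (S)-malic acid
Product: 2 2-[(2S,4S)-2-tert-butyl-5-oxo-1,3-dioxolan-4-yl]acetic acid (cis)
Conditions: t-BuCHO, p-TsOH (cat.), H2SO4 (cat.), pentane, reflux, Dean–Stark; crystallisation
Reagents that add atoms: pivalaldehyde, CC(C)(C)C=O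
Why: Acid-catalysed acetalisation of the α-hydroxy acid unit; the cis-dioxolanone (tert-butyl and CH2CO2H on one face) is the thermodynamic isomer and is purified by crystallisation.

Step 2
Reactants: 2 the cis-dioxolanone acid; 3 3-bromo-2-methylprop-1-ene
Product: 4 2-[(2S,4S)-2-tert-butyl-4-(2-methylprop-2-en-1-yl)-5-oxo-1,3-dioxolan-4-yl]acetic acid
Conditions: LiHMDS (2.2 equiv), THF, −78 °C; 3, −78 → −20 °C; 1 M HCl
Reagents that add atoms: none
Why: Enolate alkylation with self-regeneration of the stereocentre: the carboxylate–enolate dianion is alkylated anti to the tert-butyl group, so the methallyl group (C14, C13 and its methyl) replaces the former hydrogen with net retention and C15 becomes quaternary (S).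

Step 3
Reactants: 4 the alkylated acid; 5 tributyl(prop-1-en-2-yl)stannane
Product: 7 (2S,5S)-2-tert-butyl-5-(3-methyl-2-oxobut-3-en-1-yl)-5-(2-methylprop-2-en-1-yl)-1,3-dioxolan-4-one, via acid chloride 6 (not isolated)
Conditions: 1-chloro-N,N,2-trimethylprop-1-en-1-amine, CH2Cl2, 0 °C; then 5, PdCl2(PPh3)2 (3 mol%), toluene, 60 °C
Reagents that add atoms: none
Why: Neutral chlorination of the acid followed by Stille acylation gives the isopropenyl ketone (C11–C12 bond); the dioxolanone carbonyl is inert to the stannane and palladium, and no base is present that could eliminate the β-oxygen.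

Step 4
Reactants: 7 the isopropenyl ketone
Product: 9 (3S,5R)-3-hydroxy-3-(2-methylprop-2-en-1-yl)-5-(prop-1-en-2-yl)oxolan-2-one, via hydroxy dioxolanone 8 (not isolated)
Conditions: (S)-Me-CBS (20 mol%), catecholborane, toluene, −78 °C; MeOH; then CSA (10 mol%), CH2Cl2, rt
Reagents that add atoms: none
Why: CBS reduction, 1,2-selective with catecholborane: the (S)-oxazaborolidine treats the α-branched alkenyl group as the large substituent and should give the (11R)-alcohol; the γ-hydroxyl then opens the acylal-type dioxolanone (translactonisation) and pivalaldehyde is lost, giving the lactone with both alkenyl arms cis.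

Step 5
Reactants: 9 the diene lactone
Product: 10 (1S,5R)-1-hydroxy-3,4-dimethyl-6-oxabicyclo[3.2.1]oct-3-en-7-one
Conditions: Hoveyda–Grubbs-type Ru catalyst with N,N′-di-o-tolyl NHC (10 mol%), toluene (0.01 M), 80 °C, argon sparge
Reagents that add atoms: none
Why: Ring-closing metathesis of two 1,1-disubstituted alkenes held 1,3-cis by the lactone; ethene is lost and the C12=C13 tetrasubstituted alkene forms, for which the less hindered NHC catalyst is chosen.

Step 6
Reactants: 10 the bicyclic alkene
Product: 11 3,4-epoxide of 10 (12,13-epoxide), epoxide oxygen anti to the lactone bridge and on the face of the C15 hydroxyl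
Conditions: m-CPBA, NaHCO3, CH2Cl2, 0 °C
Reagents that add atoms: 3-chloroperbenzoic acid, OOC(=O)c1cccc(Cl)c1
Why: Prilezhaev epoxidation of the electron-rich tetrasubstituted alkene; the peracid should approach anti to the pseudo-axial allylic C11–O bond and the lactone bridge that cover the other face.

Step 7
Reactants: 11 the epoxy alcohol
Product: 12 C15 acetate of 11
Conditions: Ac2O, Et3N, DMAP (cat.), CH2Cl2, rt
Reagents that add atoms: acetic anhydride, CC(=O)OC(C)=O
Why: DMAP-catalysed acetylation of the only hydroxyl (tertiary, bridgehead); it supplies C1 and C2 of the tetronate.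

Step 8
Reactants: 12 the epoxy acetate
Product: 14 bridged tetronate diol (butenolide C1/C2/C16 fused at C15–C16 to the 2-oxabicyclo[2.2.2]octane; ether O between C12 and C16; C11–OH on the ether-bridge side; C13–OH on the side of the C10–C11 bridge), via spirotetronic acid epoxide 13 (not isolated)
Conditions: LiHMDS (3 equiv), THF, −78 → −20 °C; AcOH; then toluene, 60 °C
Reagents that add atoms: none
Why: Lacey–Dieckmann-type intramolecular Claisen condensation: the acetate enolate attacks the adjacent lactone carbonyl (5-exo-trig) and the C11 alkoxide is expelled, driven by formation of the tetronate anion. After acidification the tetronic acid oxygen, which lies in the plane through C15 and C12, opens the epoxide at C12 with inversion, a known way of closing oxabicyclo[2.2.2]octanes onto spirotetronates; this sets C12–O anti and C13–OH syn to the C15 oxygen.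

Step 9
Reactants: 14 the diol
Product: 15 bridged tetronate with C11 ketone and free C13 hydroxyl
Conditions: Dess–Martin periodinane, NaHCO3, CH2Cl2, 0 °C → rt
Reagents that add atoms: none
Why: Dess–Martin oxidation of the only secondary alcohol; the tertiary alcohol and tetronate are inert, and the neutral medium avoids retro-aldol cleavage of the β-hydroxy ketone.

Step 10
Reactants: 15 the hydroxy ketone
Product: 16 bridged keto tetronate C13 triethylsilyl ether (annulation precursor)
Conditions: TESOTf, 2,6-lutidine, CH2Cl2, −78 → 0 °C
Reagents that add atoms: triethylsilyl trifluoromethanesulfonate, CC[Si](CC)(CC)OS(=O)(=O)C(F)(F)F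
Why: Silyl triflate silylation of the hindered tertiary alcohol; the ether blocks retro-aldol fragmentation in the enolate chemistry and later shields one face of C11.

Step 11
Reactants: 17 meso-2,4-dimethylglutaric anhydride
Product: 18 (2R,4S)-5-methoxy-2,4-dimethyl-5-oxopentanoic acid
Conditions: quinidine (1.1 equiv), MeOH (3 equiv), toluene, −55 °C; 2 M HCl
Reagents that add atoms: methanol, CO
Why: Alkaloid-mediated desymmetrising methanolysis of a meso anhydride; general-base catalysis by the quinuclidine differentiates the enantiotopic carbonyls, leaving the free acid on the carbon that becomes C6 (see the assumption above).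

Step 12
Reactants: 18 the half ester
Product: 19 methyl (2S,4R)-5-[methoxy(methyl)amino]-2,4-dimethyl-5-oxopentanoate
Conditions: CDI, CH2Cl2, 0 °C → rt; MeNH(OMe)·HCl
Reagents that add atoms: N,O-dimethylhydroxylamine hydrochloride, CNOC.Cl
Why: Amide formation through the acyl imidazolide, mild enough to leave the α-stereocentre untouched.

Step 13
Reactants: 19 the Weinreb amide; 20 vinylmagnesium bromide
Product: 21 methyl (2S,4R)-2,4-dimethyl-5-oxohept-6-enoate
Conditions: 20 (1.3 equiv), THF, −78 → −30 °C; inverse quench into cold 1 M HCl
Reagents that add atoms: none
Why: Weinreb ketone synthesis: the chelated adduct stops after one addition and the amide reacts before the α-branched methyl ester at low temperature; the inverse acidic quench prevents conjugate addition of the released amine to the vinyl ketone.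

Step 14
Reactants: 16 the bridged keto tetronate; 21 the vinyl ketone
Product: 23 cage lactone with closed cyclopentane, C11 ketone, C13 OTES and the C8 acyl chain ending in the C3 methyl ester, via lithium enolate 22 (not isolated)
Conditions: LiHMDS (1.05 equiv), THF, −78 °C; 21 (1.1 equiv), −78 → 0 °C; AcOH, −78 °C
Reagents that add atoms: none
Why: LiHMDS removes a C10 proton of 16, the only enolisable position of the C11 ketone; the enolate cannot expel the C15 oxygen because that would create a bridgehead alkene. Conjugate addition to 21 forms C9–C10 and delivers the C8 lithium enolate 22 regiospecifically. 22 then attacks the vinylogous-carbonate carbon C16 in a 5-exo-trig Michael closure (C8–C16), and the lactone enolate is protonated at C2 on quench. The closest known reaction type is the sequential Michael–Michael [3+2] annulation of ketone enolates with enones, with enolate addition to a β-alkoxybutenolide as the ring-closing event. C10 is set by approach of the enone over the flat O–C16 bridge, away from the C13–C14 bridge with its silyl ether; an adduct on the wrong face cannot cyclise and can return through the C11 enolate. C16 follows from C10, since only the face turned toward C9 can be reached. At C8 the acyl group should take the exo position on the new ring, cis to C2, which is also the epimer expected at equilibrium. The step needs 1,4- over 1,2-addition and cyclisation before the lactone enolate meets a second enone; both are addressed by slow addition of one equivalent of the hindered enone at −78 °C, and the absence of free base protects C6.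

Step 15
Reactants: 23 the annulation product
Product: 24 C11-keto, C13-OTES precursor of the target with the eight-membered ring closed (C3 enol of the β-keto lactone)
Conditions: LiHMDS (2.5 equiv), THF (0.01 M), −78 → 0 °C; 1 M HCl
Reagents that add atoms: none
Why: Intramolecular Claisen (Dieckmann) condensation: the bulky amide should deprotonate the unhindered lactone methylene C2 faster than the ketone methines, and the enolate acylates on the C3 ester held nearby by the cis C8/C16 substituents. Deprotonation of the β-keto lactone makes the C2–C3 closure irreversible, and acidification gives the hydrogen-bonded C3 enol.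

Step 16
Reactants: 24 the C11 ketone
Product: 25 C13 triethylsilyl ether of the target
Conditions: NaBH4, MeOH/CH2Cl2, −40 °C
Reagents that add atoms: none
Why: Borohydride should reduce the strained α-alkoxy bicyclic C11 ketone before the doubly α-branched C7 ketone, while the β-keto lactone is protected as its enolate. Hydride enters from the ether-oxygen face, anti to the C13 silyl ether, so C11–OH ends syn to C13–O.

Step 17
Reactants: 25 the silyl ether
Product: 26 CNP0073203.1
Conditions: HF·pyridine, THF/pyridine, 0 °C → rt
Reagents that add atoms: none
Why: Buffered fluoride cleavage of the tertiary silyl ether; the conditions are too mild to open the ether bridge or epimerise C6 and C8.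

## Compound list

1 | (S)-malic acid | O[C@@H](CC(=O)O)C(=O)O | starting material
2 | 2-[(2S,4S)-2-tert-butyl-5-oxo-1,3-dioxolan-4-yl]acetic acid | OC(=O)C[C@@H]1O[C@H](C(C)(C)C)OC1=O | intermediate
3 | 3-bromo-2-methylprop-1-ene | CC(=C)CBr | starting material
4 | 2-[(2S,4S)-2-tert-butyl-4-(2-methylprop-2-en-1-yl)-5-oxo-1,3-dioxolan-4-yl]acetic acid | OC(=O)C[C@]1(CC(C)=C)O[C@H](C(C)(C)C)OC1=O | intermediate
5 | tributyl(prop-1-en-2-yl)stannane | CCCC[Sn](CCCC)(CCCC)C(C)=C | starting material
6 | 2-[(2S,4S)-2-tert-butyl-4-(2-methylprop-2-en-1-yl)-5-oxo-1,3-dioxolan-4-yl]acetyl chloride | ClC(=O)C[C@]1(CC(C)=C)O[C@H](C(C)(C)C)OC1=O | intermediate (not isolated)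
7 | (2S,5S)-2-tert-butyl-5-(3-methyl-2-oxobut-3-en-1-yl)-5-(2-methylprop-2-en-1-yl)-1,3-dioxolan-4-one | CC(=C)C(=O)C[C@]1(CC(C)=C)O[C@H](C(C)(C)C)OC1=O | intermediate
8 | (2S,5S)-2-tert-butyl-5-[(2R)-2-hydroxy-3-methylbut-3-en-1-yl]-5-(2-methylprop-2-en-1-yl)-1,3-dioxolan-4-one | CC(=C)[C@H](O)C[C@]1(CC(C)=C)O[C@H](C(C)(C)C)OC1=O | intermediate (not isolated)
9 | (3S,5R)-3-hydroxy-3-(2-methylprop-2-en-1-yl)-5-(prop-1-en-2-yl)oxolan-2-one | O[C@@]1(CC(C)=C)C[C@@H](OC1=O)C(C)=C | intermediate
10 | (1S,5R)-1-hydroxy-3,4-dimethyl-6-oxabicyclo[3.2.1]oct-3-en-7-one | O[C@@]12C[C@@H](OC1=O)C(C)=C(C)C2 | intermediate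
11 | 3,4-epoxide of 10, epoxide oxygen anti to the lactone bridge | O[C@@]12C[C@@H](OC1=O)[C@]3(C)O[C@]3(C)C2 | intermediate
12 | C15 acetate of 11 | CC(=O)O[C@@]12C[C@@H](OC1=O)[C@]3(C)O[C@]3(C)C2 | intermediate
13 | spirotetronic acid with C11 hydroxyl and 12,13-epoxide | OC1=CC(=O)O[C@@]12C[C@@H](O)[C@]3(C)O[C@]3(C)C2 | intermediate (not isolated)
14 | bridged tetronate diol (C11–OH, C13–OH) | O=C1C=C2O[C@]3(C)[C@H](O)C[C@]2(C[C@@]3(C)O)O1 | intermediate
15 | bridged tetronate, C11 ketone, C13–OH | O=C1C=C2O[C@]3(C)C(=O)C[C@]2(C[C@@]3(C)O)O1 | intermediate
16 | bridged keto tetronate, C13 triethylsilyl ether | O=C1C=C2O[C@]3(C)C(=O)C[C@]2(C[C@@]3(C)O[Si](CC)(CC)CC)O1 | intermediate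
17 | meso-2,4-dimethylglutaric anhydride | C[C@@H]1C[C@H](C)C(=O)OC1=O | starting material
18 | (2R,4S)-5-methoxy-2,4-dimethyl-5-oxopentanoic acid | OC(=O)[C@H](C)C[C@H](C)C(=O)OC | intermediate
19 | methyl (2S,4R)-5-[methoxy(methyl)amino]-2,4-dimethyl-5-oxopentanoate | CON(C)C(=O)[C@H](C)C[C@H](C)C(=O)OC | intermediate
20 | vinylmagnesium bromide | C=C[Mg]Br | starting material
21 | methyl (2S,4R)-2,4-dimethyl-5-oxohept-6-enoate | C=CC(=O)[C@H](C)C[C@H](C)C(=O)OC | intermediate
22 | lithium (Z)-C8 enolate of the C10 Michael adduct of 16 and 21 | O=C1C=C2O[C@]3(C)C(=O)[C@H](C/C=C(\[O-])[C@H](C)C[C@H](C)C(=O)OC)[C@]2(C[C@@]3(C)O[Si](CC)(CC)CC)O1.[Li+] | intermediate (not isolated)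
23 | cage lactone with closed cyclopentane, C11 ketone, C13 OTES and C8 acyl chain | COC(=O)[C@@H](C)C[C@@H](C)C(=O)[C@@H]1C[C@H]2C(=O)[C@@]3(C)O[C@@]14CC(=O)O[C@@]24C[C@@]3(C)O[Si](CC)(CC)CC | intermediate
24 | 11-oxo, 13-O-triethylsilyl derivative of the target (C3 enol) | C[C@@H]1C[C@H](C)/C(O)=C2/C(=O)O[C@]34C[C@@](C)(O[Si](CC)(CC)CC)[C@]5(C)O[C@]23[C@@H](C[C@H]4C5=O)C1=O | intermediate
25 | 13-O-triethylsilyl ether of the target | C[C@@H]1C[C@H](C)/C(O)=C2/C(=O)O[C@]34C[C@@](C)(O[Si](CC)(CC)CC)[C@]5(C)O[C@]23[C@@H](C[C@H]4[C@@H]5O)C1=O | intermediate
26 | CNP0073203.1 | C[C@@H]1C[C@H](C)/C(O)=C2/C(=O)O[C@]34C[C@@](C)(O)[C@]5(C)O[C@]23[C@@H](C[C@H]4[C@@H]5O)C1=O | target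

## Step count and risks

Total: 17 steps. Longest linear sequence: 14 steps (steps 1–10, then 14–17). The enone branch (steps 11–13) joins at step 14.

**Step 14 (key step).** The second Michael addition may be too slow on the weakly electrophilic tetronate, so that enolate 22 is protonated or adds to more enone; the lactone enolate may also expel the C12 alkoxide (ring-opening of the ether bridge), and proton exchange could epimerise C6. Fallback, from 16 and 21 back to 23: 16 is converted with TMSOTf/Et3N into its trimethylsilyl enol ether F1. F1 and 21 are combined with catalytic triflimide in CH2Cl2 at −78 °C (Mukaiyama–Michael). Silyl transfer gives the C8 silyl enol ether F2 in the flask, which adds to the acid-activated tetronate; aqueous work-up returns 23. No basic species is present in this variant.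

**Step 15 (eight-membered Claisen).** Enolisation may occur at the ketone methines instead of C2 (epimerisation of C6 or C8, retro-Michael opening of the cyclopentane), or the medium-ring closure may lose to intermolecular condensation. Fallback, from 23 back to 24: the methyl ester is hydrolysed selectively with trimethyltin hydroxide to acid F3, which is activated with CDI as acyl imidazolide F4. Brief treatment of F4 with LiHMDS at −78 °C should then close the ring, because the imidazolide acylates the lactone enolate much faster than a methyl ester.

**Step 8 (Claisen onto the lactone, epoxide opening).** The tetrasubstituted epoxide may ionise at C13, which the tetronate cannot reach, leading to elimination or hydration; the liberated C11 hydroxyl may also condense with the tetronic acid. Fallback, from 12 back to 14: after the Claisen step and acidification, the tetronic acid is O-methylated with trimethylsilyldiazomethane to methyl tetronate F5. Heating F5 with LiCl in DMSO demethylates it and releases the tetronate anion, which opens the epoxide at C12 under non-acidic conditions to give 14.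

**Step 5 (tetrasubstituted, bridging metathesis).** The catalyst may stall on two 1,1-disubstituted alkenes that must close a bridged ring, giving dimers instead. Fallback, from 7 back to 10: after the CBS reduction the alcohol is silylated before lactonisation to TBS ether F6. Metathesis of this unconstrained 1,7-diene gives cyclohexene F7. TBAF then removes the silyl group, and the C11 alkoxide opens the dioxolanone to give 10.

**Step 16 (chemo- and face-selective reduction).** The C7 ketone may be reduced as well. Fallback, from 23 back to 25: the order is reversed. 23 is reduced with NaBH4 at −78 °C, where C7 is an acyclic, doubly branched ketone, to give alcohol F8. The Claisen closure is then run on F8 with one more equivalent of base and gives 25 directly.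

## Further compounds

F1 | step 14 | trimethylsilyl enol ether (C10=C11) of 16 | O=C1C=C2O[C@]3(C)C(O[Si](C)(C)C)=C[C@]2(C[C@@]3(C)O[Si](CC)(CC)CC)O1
F2 | step 14 | C8 trimethylsilyl enol ether of the mono-Michael adduct | O=C1C=C2O[C@]3(C)C(=O)[C@H](C/C=C(\O[Si](C)(C)C)[C@H](C)C[C@H](C)C(=O)OC)[C@]2(C[C@@]3(C)O[Si](CC)(CC)CC)O1
F3 | step 15 | C3 carboxylic acid of 23 | OC(=O)[C@@H](C)C[C@@H](C)C(=O)[C@@H]1C[C@H]2C(=O)[C@@]3(C)O[C@@]14CC(=O)O[C@@]24C[C@@]3(C)O[Si](CC)(CC)CC
F4 | step 15 | C3 acyl imidazolide of 23 | O=C(n1ccnc1)[C@@H](C)C[C@@H](C)C(=O)[C@@H]1C[C@H]2C(=O)[C@@]3(C)O[C@@]14CC(=O)O[C@@]24C[C@@]3(C)O[Si](CC)(CC)CC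
F5 | step 8 | spiro methyl tetronate with C11 hydroxyl and 12,13-epoxide | COC1=CC(=O)O[C@@]12C[C@@H](O)[C@]3(C)O[C@]3(C)C2
F6 | step 5 | tert-butyldimethylsilyl ether of 8 | CC(=C)[C@H](O[Si](C)(C)C(C)(C)C)C[C@]1(CC(C)=C)O[C@H](C(C)(C)C)OC1=O
F7 | step 5 | spiro dioxolanone 3,4-dimethylcyclohexene with C11 OTBS | CC1=C(C)[C@H](O[Si](C)(C)C(C)(C)C)C[C@]2(C1)O[C@H](C(C)(C)C)OC2=O
F8 | step 16 | C11 alcohol of 23 | COC(=O)[C@@H](C)C[C@@H](C)C(=O)[C@@H]1C[C@H]2[C@H](O)[C@@]3(C)O[C@@]14CC(=O)O[C@@]24C[C@@]3(C)O[Si](CC)(CC)CC
A1 | alternative 1 | methyl 4-hydroxy-1-methyl-3-oxo-7-(4,4,5,5-tetramethyl-1,3,2-dioxaborolan-2-yl)-2-oxabicyclo[2.2.2]oct-5-ene-8-carboxylate | O[C@@]1(C(=O)O2)C=C[C@@]2(C)[C@@H](B3OC(C)(C)C(C)(C)O3)[C@@H]1C(=O)OC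
A2 | alternative 1 | 3-hydroxy-6-methyl-2H-pyran-2-one | Cc1ccc(O)c(=O)o1
A3 | alternative 1 | methyl (E)-3-(4,4,5,5-tetramethyl-1,3,2-dioxaborolan-2-yl)prop-2-enoate | COC(=O)/C=C/B1OC(C)(C)C(C)(C)O1
A4 | alternative 2 | cis-hydrindane-fused butenolide with C11/C13 acetonide and C12 OTMS | O=C1C=C2CC[C@H]3[C@@H]4OC(C)(C)O[C@](C)(C[C@@]23O1)[C@]4(C)O[Si](C)(C)C
A5 | alternative 2 | cyclohexanone with tethered ynoate (precursor of A4) | COC(=O)C#CCC[C@H]1[C@@H]2OC(C)(C)O[C@](C)(CC1=O)[C@]2(C)O[Si](C)(C)C
A6 | alternative 3 | C3 methyl enol ether of the target | C[C@@H]1C[C@H](C)/C(OC)=C2/C(=O)O[C@]34C[C@@](C)(O)[C@]5(C)O[C@]23[C@@H](C[C@H]4[C@@H]5O)C1=O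
A7 | alternative 3 | seven-membered-ring ketone lacking C6 | O=C1C[C@H](C)/C(OC)=C2/C(=O)O[C@]34C[C@@](C)(O)[C@]5(C)O[C@]23[C@H]1C[C@H]4[C@@H]5O
A8 | alternative 3 | diazoethane | CC=[N+]=[N-]
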